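The route closes the tetrahydrofuran ring O12–C11–C10–C8a–C8 last, by a thermal Claisen/Diels–Alder cascade that copies the presumed biosynthesis of the cage. The precursor is a flat, fully assembled aromatic spiro compound: the spiro-acylal (1,3-benzodioxin-4-one) and the chromene-dione ring A are in place, and the benzene ring carries 1,1-dimethylallyl ethers on the oxygens of C7 and C8 (O12). The step exploits the feature that O12 holds a CMe2–CH=CH2 arm (C11, C10, C9) beside the latent diene C8a=C4a–C5=C6. A [3,3] shift of the O7 allyl group to C8 unmasks the diene, and one cycloaddition then closes the tetrahydrofuran ring and the bicyclo[2.2.2]octene bridge, setting four stereocentres.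

Key step: step 11

Locants: spiro[1,3-benzodioxine-2,7'-chromene] numbering is used throughout and kept for the cage (O1, C2 = C7' spiro, O3, C4=O, C4a, C5–C8, C8a; primed O1'–C8a' for the chromene; ring A = C4a'–C8a'). The arm on C8 is O12–C11(Me2)–C10H=C9H2.

Assumption: C2 (reversible oxa-Michael adduct) and C6' (enolisable) are epimerisable, and their configuration in the target (prenyl on C6' cis to O3) is taken to be the thermodynamically preferred one.

Step 1
Reactants: 1 2-methylbut-3-en-2-ol
Product: 2 tert-butyl 2-methylbut-3-en-2-yl carbonate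
Conditions: n-BuLi, THF, −78 °C; Boc2O, −78 °C to rt; aq. NH4Cl
Reagents that add atoms: di-tert-butyl dicarbonate CC(C)(C)OC(=O)OC(=O)OC(C)(C)C
Why: O-alkoxycarbonylation of the lithium alkoxide of a tertiary allylic alcohol with Boc2O gives the mixed carbonate that serves as precursor of the 1,1-dimethylallyl palladium electrophile.

Step 2
Reactants: 3 methyl 2,3,4-trihydroxybenzoate; 2 tert-butyl 2-methylbut-3-en-2-yl carbonate
Product: 4 methyl 2-hydroxy-3,4-bis[(2-methylbut-3-en-2-yl)oxy]benzoate
Conditions: Pd(PPh3)4 (cat.), THF, 0 °C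
Reagents that add atoms: none
Why: Decarboxylative Tsuji–Trost O-allylation, in which the tert-butoxide released on ionisation deprotonates the free phenols at C3 and C4 and each phenoxide attacks the more substituted allyl terminus under kinetic control, while the ester-chelated OH at C2 stays free.

Step 3
Reactants: 4 methyl 2-hydroxy-3,4-bis[(2-methylbut-3-en-2-yl)oxy]benzoate
Product: 6 methyl 2,5-dihydroxy-3,4-bis[(2-methylbut-3-en-2-yl)oxy]benzoate, via quinone ester 5 (not isolated)
Conditions: (KSO3)2NO (Fremy's salt), KH2PO4, acetone/H2O, 0 °C; then aq. Na2S2O4 in the same flask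
Reagents that add atoms: potassium nitrosodisulfonate [K+].[K+].[O]N(S(=O)(=O)[O-])S(=O)(=O)[O-]
Why: Teuber oxidation of the phenol at its free para position (C5) gives the para-quinone, which is reduced at once, before its allyl vinyl ether units can rearrange, so that the net result is a para-hydroxylation.

Step 4
Reactants: 6 methyl 2,5-dihydroxy-3,4-bis[(2-methylbut-3-en-2-yl)oxy]benzoate
Product: 7 methyl 2-hydroxy-5-[(4-methoxybenzyl)oxy]-3,4-bis[(2-methylbut-3-en-2-yl)oxy]benzoate
Conditions: 4-methoxybenzyl chloride, K2CO3, n-Bu4NI (cat.), DMF, rt, argon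
Reagents that add atoms: 4-methoxybenzyl chloride COc1ccc(CCl)cc1
Why: Williamson etherification is selective for the free OH at C5 because the OH at C2 is hydrogen-bonded to the ester and flanked on both sides, and the PMB group can later be removed oxidatively from a tertiary carbon.

Step 5
Reactants: 7 methyl 2-hydroxy-5-[(4-methoxybenzyl)oxy]-3,4-bis[(2-methylbut-3-en-2-yl)oxy]benzoate
Product: 8 2-hydroxy-5-[(4-methoxybenzyl)oxy]-3,4-bis[(2-methylbut-3-en-2-yl)oxy]benzoic acid
Conditions: LiOH·H2O, THF/MeOH/H2O, 40 °C; then 1 M HCl to pH 3–4, 0 °C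
Reagents that add atoms: lithium hydroxide [Li+].[OH-]
Why: Saponification of the methyl ester; the tertiary allyl aryl ethers and the PMB ether are stable to base, and the cold, weakly acidic work-up avoids cleavage of the 1,1-dimethylallyl ethers.

Step 6
Reactants: 9 2,6-dimethoxy-1,4-benzoquinone; 10 tributyl(3-methylbut-2-en-1-yl)stannane (Bu3SnCH2CH=CMe2)
Product: 12 2,6-dimethoxy-3-(3-methylbut-2-en-1-yl)-1,4-benzoquinone, via prenylhydroquinone 11 (not isolated)
Conditions: BF3·OEt2, CH2Cl2, −78 °C; aq. NaHCO3; then Ag2O, Et2O, rt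
Reagents that add atoms: none
Why: Lewis acid-mediated allylation of a quinone with an allylstannane (1,2-addition at the unhindered C4 carbonyl through the γ-carbon, then [3,3] shift) places the linear prenyl group on C3, which is equivalent to C5, and Ag2O returns the hydroquinone to the quinone level.

Step 7
Reactants: 12 2,6-dimethoxy-3-(3-methylbut-2-en-1-yl)-1,4-benzoquinone
Product: 13 2,6-dihydroxy-3-(3-methylbut-2-en-1-yl)-1,4-benzoquinone
Conditions: 2 M NaOH, MeOH, 60 °C, argon; then 1 M HCl, 0 °C
Reagents that add atoms: sodium hydroxide [Na+].[OH-]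
Why: Addition–elimination hydrolysis of both vinylogous methyl esters by hydroxide gives the bis(vinylogous acid); the prenyl group is inert to base and the cold dilute acid is too mild for chroman formation.

Step 8
Reactants: 13 2,6-dihydroxy-3-(3-methylbut-2-en-1-yl)-1,4-benzoquinone; 14 3-methylbut-2-enal
Product: 15 7-hydroxy-2,2-dimethyl-6-(3-methylbut-2-en-1-yl)-2H-chromene-5,8-dione
Conditions: ethylenediammonium diacetate (cat.), MeOH, rt
Reagents that add atoms: none
Why: Knoevenagel condensation at C5, the only unsubstituted nucleophilic carbon, followed by oxa-6π electrocyclisation of the dienone (formal [3+3] chromene annulation) gives the para-quinone pyran, which is thermodynamically preferred over the ortho-quinone isomer.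

Step 9
Reactants: 8 2-hydroxy-5-[(4-methoxybenzyl)oxy]-3,4-bis[(2-methylbut-3-en-2-yl)oxy]benzoic acid; 15 7-hydroxy-2,2-dimethyl-6-(3-methylbut-2-en-1-yl)-2H-chromene-5,8-dione
Product: 17 racemic (2S*,6'S*)-6-[(4-methoxybenzyl)oxy]-2',2'-dimethyl-6'-(3-methylbut-2-en-1-yl)-7,8-bis[(2-methylbut-3-en-2-yl)oxy]-6'H-spiro[benzo[d][1,3]dioxine-2,7'-chromene]-4,5',8'-trione, via open quinone ester 16 (not isolated)
Conditions: EDC·HCl, Et3N, DMAP (cat.), CH2Cl2, 0 °C to rt
Reagents that add atoms: none
Why: Steglich esterification of the vinylogous acid 15 is followed by 6-exo-trig oxa-Michael addition of the ortho phenoxide to C7' of the acyloxyquinone, a spiro-acylal closure known in this compound class for alkoxide donors; C2 forms as a racemate and C6' is set by reversible enolate protonation under thermodynamic control, the prenyl group taking the side of O3, away from O1 and its crowded C8 substituent.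

Step 10
Reactants: 17 racemic spiro-acylal
Product: 18 (2S,6'S)-6-[(4-methoxybenzyl)oxy]-2',2'-dimethyl-6'-(3-methylbut-2-en-1-yl)-7,8-bis[(2-methylbut-3-en-2-yl)oxy]-6'H-spiro[benzo[d][1,3]dioxine-2,7'-chromene]-4,5',8'-trione
Conditions: preparative SFC, amylose tris(3,5-dimethylphenylcarbamate) stationary phase, CO2/i-PrOH, 35 °C
Reagents that add atoms: none
Why: Resolution of the racemate on a chiral stationary phase under neutral conditions, under which C2 and C6' should be configurationally stable; the (2R,6'R) enantiomer can be racemised with amine base through the open quinone ester and recycled.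

Step 11
Reactants: 18 (2S,6'S)-spiro-acylal bis(1,1-dimethylallyl) ether
Product: 20 (2S,6'S,6R,8R,8aS,10S)-caged spiro-acylal carrying the C6 oxygen as PMB ether, via C8-prenyl dienone 19 (not isolated)
Conditions: PhMe (degassed, base-free), 110 °C, sealed tube
Reagents that add atoms: none
Why: Heating induces a reversible aromatic Claisen ([3,3]) shift of the O7 1,1-dimethylallyl group onto C8 to give the cyclohexa-2,4-dienone 19, in which C8 carries a prenyl group and O12 with its C11(Me2)–C10H=C9H2 arm, and this arm then adds across C8a and C6 of the diene C8a=C4a–C5=C6 in an irreversible intramolecular Diels–Alder reaction. The closest known reaction type is the Claisen/Diels–Alder cascade of catechol bis(1,1-dimethylallyl) ethers that builds the 4-oxatricyclo[4.3.1.0(3,7)]dec-8-en-2-one cage of the Garcinia xanthones and is held to be its biosynthesis. The tetrahydrofuran ring O12–C11–C10–C8a–C8 closes through the C10–C8a bond of a type 1 intramolecular [4+2] cycloaddition (three-atom tether C8–O12–C11, exo with respect to both reacting π bonds), and the second σ bond C9–C6 completes the bicyclo[2.2.2]octene. C8 is set in the Claisen step and, since the tether lets the vinyl group reach only the diene face that bears O12, it dictates C8a, C10 and C6 (8R,8aS,10S,6R); the sense at C8 itself is relayed from the spiro centre C2, because the two C8 epimers of 19 interconvert through 18 and the cycloaddition should take place at C8a on the face of the flat C8' carbonyl, anti to the bulkier sp3 branch C6'H(prenyl), as additions to the β-carbon of 2-substituted 1,3-dioxin-4-ones occur anti to the larger acetal substituent. The step needs site selectivity (migration of the O7 and not the O12 allyl group), which is secured by O7 being para to the C4 carbonyl and by the electron-poor acylal oxygen O1 on C8a, and it needs an intact diene, which the PMB enol ether at C6 provides. Base-free toluene keeps C6' and the spiro acetal from epimerising by enolisation or retro-oxa-Michael opening.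

Step 12
Reactants: 20 caged spiro-acylal PMB ether
Product: 21 target (2S,6'S,6R,8R,8aS,10S)-caged spiro-acylal with free bridgehead OH at C6
Conditions: DDQ, CH2Cl2/pH 7 phosphate buffer, 0 °C to rt
Reagents that add atoms: none
Why: Oxidative PMB ether cleavage, in which DDQ abstracts a benzylic hydride, water traps the oxocarbenium ion and the hemiacetal collapses to the bridgehead tertiary alcohol; the neutral buffered medium should leave the acylal, the prenyl groups and all six stereocentres untouched.

Compound list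
1 | 2-methylbut-3-en-2-ol | C=CC(C)(C)O | starting material
2 | tert-butyl 2-methylbut-3-en-2-yl carbonate | C=CC(C)(C)OC(=O)OC(C)(C)C | intermediate
3 | methyl 2,3,4-trihydroxybenzoate | COC(=O)c1ccc(O)c(O)c1O | starting material
4 | methyl 2-hydroxy-3,4-bis[(2-methylbut-3-en-2-yl)oxy]benzoate | COC(=O)c1ccc(OC(C)(C)C=C)c(OC(C)(C)C=C)c1O | intermediate
5 | methyl 4,5-bis[(2-methylbut-3-en-2-yl)oxy]-3,6-dioxocyclohexa-1,4-diene-1-carboxylate (not isolated) | COC(=O)C1=CC(=O)C(OC(C)(C)C=C)=C(OC(C)(C)C=C)C1=O | intermediate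
6 | methyl 2,5-dihydroxy-3,4-bis[(2-methylbut-3-en-2-yl)oxy]benzoate | COC(=O)c1cc(O)c(OC(C)(C)C=C)c(OC(C)(C)C=C)c1O | intermediate
7 | methyl 2-hydroxy-5-[(4-methoxybenzyl)oxy]-3,4-bis[(2-methylbut-3-en-2-yl)oxy]benzoate | COC(=O)c1cc(OCc2ccc(OC)cc2)c(OC(C)(C)C=C)c(OC(C)(C)C=C)c1O | intermediate
8 | 2-hydroxy-5-[(4-methoxybenzyl)oxy]-3,4-bis[(2-methylbut-3-en-2-yl)oxy]benzoic acid | OC(=O)c1cc(OCc2ccc(OC)cc2)c(OC(C)(C)C=C)c(OC(C)(C)C=C)c1O | intermediate
9 | 2,6-dimethoxy-1,4-benzoquinone | COC1=CC(=O)C=C(OC)C1=O | starting material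
10 | tributyl(3-methylbut-2-en-1-yl)stannane | CCCC[Sn](CCCC)(CCCC)CC=C(C)C | starting material
11 | 2,6-dimethoxy-3-(3-methylbut-2-en-1-yl)benzene-1,4-diol (not isolated) | COc1cc(O)c(CC=C(C)C)c(OC)c1O | intermediate
12 | 2,6-dimethoxy-3-(3-methylbut-2-en-1-yl)-1,4-benzoquinone | COC1=CC(=O)C(CC=C(C)C)=C(OC)C1=O | intermediate
13 | 2,6-dihydroxy-3-(3-methylbut-2-en-1-yl)-1,4-benzoquinone | OC1=CC(=O)C(CC=C(C)C)=C(O)C1=O | intermediate
14 | 3-methylbut-2-enal | CC(C)=CC=O | starting material
15 | 7-hydroxy-2,2-dimethyl-6-(3-methylbut-2-en-1-yl)-2H-chromene-5,8-dione | CC(C)=CCC1=C(O)C(=O)C2=C(C=CC(C)(C)O2)C1=O | intermediate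
16 | 2,2-dimethyl-6-(3-methylbut-2-en-1-yl)-5,8-dioxo-5,8-dihydro-2H-chromen-7-yl 2-hydroxy-5-[(4-methoxybenzyl)oxy]-3,4-bis[(2-methylbut-3-en-2-yl)oxy]benzoate (not isolated) | CC(C)=CCC1=C(OC(=O)c3cc(OCc4ccc(OC)cc4)c(OC(C)(C)C=C)c(OC(C)(C)C=C)c3O)C(=O)C2=C(C=CC(C)(C)O2)C1=O | intermediate
17 | racemic (2S*,6'S*)-6-[(4-methoxybenzyl)oxy]-2',2'-dimethyl-6'-(3-methylbut-2-en-1-yl)-7,8-bis[(2-methylbut-3-en-2-yl)oxy]-6'H-spiro[benzo[d][1,3]dioxine-2,7'-chromene]-4,5',8'-trione (both enantiomers) | CC(C)=CC[C@H]1C(=O)C2=C(OC(C)(C)C=C2)C(=O)[C@@]12OC(=O)c1cc(OCc3ccc(OC)cc3)c(OC(C)(C)C=C)c(OC(C)(C)C=C)c1O2.CC(C)=CC[C@@H]1C(=O)C2=C(OC(C)(C)C=C2)C(=O)[C@]12OC(=O)c1cc(OCc3ccc(OC)cc3)c(OC(C)(C)C=C)c(OC(C)(C)C=C)c1O2 | intermediate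
18 | (2S,6'S)-enantiomer of 17 | CC(C)=CC[C@H]1C(=O)C2=C(OC(C)(C)C=C2)C(=O)[C@@]12OC(=O)c1cc(OCc3ccc(OC)cc3)c(OC(C)(C)C=C)c(OC(C)(C)C=C)c1O2 | intermediate
19 | (2S,6'S,8R)-dienone: C7 ketone, C8 bearing prenyl and O12–C(Me)2–CH=CH2, diene C8a=C4a–C5=C6(OPMB) (not isolated) | CC(C)=CC[C@H]1C(=O)C2=C(OC(C)(C)C=C2)C(=O)[C@@]12OC(=O)C1=C(O2)[C@@](CC=C(C)C)(OC(C)(C)C=C)C(=O)C(OCc2ccc(OC)cc2)=C1 | intermediate
20 | (2S,6'S,6R,8R,8aS,10S)-cage: C8 and C8a bridged by O12–C11(Me2)–C10H, C9H2 bridge from C10 to C6, C6–OPMB, C7 ketone, C4a=C5 alkene, C8 prenyl | CC(C)=CC[C@H]1C(=O)C2=C(OC(C)(C)C=C2)C(=O)[C@@]12OC(=O)C1=C[C@]3(OCc5ccc(OC)cc5)C[C@H]4C(C)(C)O[C@@](CC=C(C)C)(C3=O)[C@@]14O2 | intermediate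
21 | target CNP0222516.1, (2S,6'S,6R,8R,8aS,10S)-cage with free C6–OH | CC(C)=CC[C@H]1C(=O)C2=C(OC(C)(C)C=C2)C(=O)[C@@]12OC(=O)C1=C[C@]3(O)C[C@H]4C(C)(C)O[C@@](CC=C(C)C)(C3=O)[C@@]14O2 | target

Total steps: 12. Longest linear sequence: 9 (steps 1, 2, 3, 4, 5, 9, 10, 11, 12).

Steps most likely to fail

Step 11. The facial selectivity of the cycloaddition relative to the spiro centre C2 may be low or opposite to the one argued, and the O12 allyl group may migrate to C7 instead, which leads to the isomeric cage. The fallback sets out from 17 and makes the outcome independent of the facial preference. The (2R,6'R)-enantiomer of 18 F1, which step 10 also delivers, is heated in the same way. From it the cage of the wanted absolute configuration arises on the other diene face, as the C2,C6'-bis-epimer of 20 F2, which is separated from its diastereomer on silica. Because C2 is an oxa-Michael adduct and C6' is enolisable, F2 is then equilibrated with a catalytic amine base (DBU, CH2Cl2, rt) through the open quinone ester alkoxide. This retro-oxa-Michael/oxa-Michael sequence is the known way to set this spiro centre with a tertiary alkoxide donor, and it brings the material back to the route at 20.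

Step 9. The ring–chain equilibrium of the phenoxide conjugate addition may lie on the side of the open quinone ester, and the acyl group may migrate between O7' and O5' of the ambident hydroxyquinone. The fallback sets out from 16, generated from 8 and 15 as in step 9. TBSOTf/Et3N in CH2Cl2 at −78 °C activates the quinone for attack by the phenol and traps the dienolate on O5', giving the racemic spiro silyl dienol ether F3 without a ring–chain equilibrium. F3 is resolved as in step 10 to its (2S)-enantiomer F4. The cascade of step 11 is run on F4 to give the caged silyl dienol ether F5. Buffered desilylation (TBAF/AcOH, THF, 0 °C) then releases the C5' ketone with thermodynamic protonation at C6', at a stage where O1 sits on a tertiary alkyl carbon, and the material returns to the route at 20.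

Step 7. Exhaustive hydrolysis may stall at the mono-anion, and the doubly enolic dihydroxyquinone 13 may self-condense at its free C5 position on acidification. The fallback sets out from 9 and avoids both the stannane and 13. Mild hydrolysis (1 M NaOH, rt, then HCl) gives 2-hydroxy-6-methoxy-1,4-benzoquinone F6. Chromene annulation of F6 with 14 (ethylenediammonium diacetate, MeOH) gives 7-methoxy-2,2-dimethyl-2H-chromene-5,8-dione F7. Hydrolysis of this neutral vinylogous ester gives 7-hydroxy-2,2-dimethyl-2H-chromene-5,8-dione F8. Tsuji–Trost C-prenylation of the vinylogous acid F8 with carbonate 2 and Pd(PPh3)4 (THF, rt) delivers the linear prenyl group at C6', since C-allylation is the thermodynamic outcome for such soft carbon nucleophiles, and returns to the route at 15.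

Further compounds
F1 | step 11 | (2R,6'R)-enantiomer of 18 | CC(C)=CC[C@@H]1C(=O)C2=C(OC(C)(C)C=C2)C(=O)[C@]12OC(=O)c1cc(OCc3ccc(OC)cc3)c(OC(C)(C)C=C)c(OC(C)(C)C=C)c1O2
F2 | step 11 | (2R,6'R,6R,8R,8aS,10S)-cage, the C2,C6'-bis-epimer of 20 | CC(C)=CC[C@@H]1C(=O)C2=C(OC(C)(C)C=C2)C(=O)[C@]12OC(=O)C1=C[C@]3(OCc5ccc(OC)cc5)C[C@H]4C(C)(C)O[C@@](CC=C(C)C)(C3=O)[C@@]14O2
F3 | step 9 | racemic 5'-(tert-butyldimethylsilyloxy) spiro dienol ether of 17 (ring A as C5'=C6' silyl enol ether, both enantiomers) | CC(C)=CCC1=C(O[Si](C)(C)C(C)(C)C)C2=C(OC(C)(C)C=C2)C(=O)[C@@]13OC(=O)c1cc(OCc4ccc(OC)cc4)c(OC(C)(C)C=C)c(OC(C)(C)C=C)c1O3.CC(C)=CCC1=C(O[Si](C)(C)C(C)(C)C)C2=C(OC(C)(C)C=C2)C(=O)[C@]13OC(=O)c1cc(OCc4ccc(OC)cc4)c(OC(C)(C)C=C)c(OC(C)(C)C=C)c1O3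
F4 | step 9 | (2S)-enantiomer of F3 | CC(C)=CCC1=C(O[Si](C)(C)C(C)(C)C)C2=C(OC(C)(C)C=C2)C(=O)[C@@]13OC(=O)c1cc(OCc4ccc(OC)cc4)c(OC(C)(C)C=C)c(OC(C)(C)C=C)c1O3
F5 | step 9 | (2S,6R,8R,8aS,10S)-caged 5'-silyl dienol ether (20 with ring A as C5'=C6' silyl enol ether) | CC(C)=CCC1=C(O[Si](C)(C)C(C)(C)C)C2=C(OC(C)(C)C=C2)C(=O)[C@@]13OC(=O)C1=C[C@]4(OCc5ccc(OC)cc5)C[C@H]6C(C)(C)O[C@@](CC=C(C)C)(C4=O)[C@@]16O3
F6 | step 7 | 2-hydroxy-6-methoxy-1,4-benzoquinone | COC1=CC(=O)C=C(O)C1=O
F7 | step 7 | 7-methoxy-2,2-dimethyl-2H-chromene-5,8-dione | COC1=CC(=O)C2=C(OC(C)(C)C=C2)C1=O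
F8 | step 7 | 7-hydroxy-2,2-dimethyl-2H-chromene-5,8-dione | OC1=CC(=O)C2=C(OC(C)(C)C=C2)C1=O
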